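Numbering the chain from the ester carbon (C1) to the alkene terminus (C18), the C7–C13 tether is cut at C7=C8 and C12=C13. This leaves a 1,2-dioxane aldehyde (C1–C7), an acyclic peroxyketal aldehyde (C13–C18) and an (R)-methyl-branched C8–C12 linchpin with a phosphonium at C12 and a phenyltetrazolyl sulfone at C8. In one flask the ylide end olefinates the C13 aldehyde and, after a second base charge, the sulfone end olefinates the C7 aldehyde, completing the carbon skeleton. The step exploits that C6 of the dioxane ring and C14 are fully substituted peroxide carbons, so neither aldehyde can enolise or eliminate, and that C8–C12 carries only the C10 methyl centre.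

Key step: step 21

Remark: the target numbering C1–C18 is used for all intermediates. CIP labels at C6, C10 and C14 change with the neighbouring groups in some intermediates although the spatial arrangement stays the same; the SMILES strings are decisive.
Remark: the perhydrolysis of step 2 is assumed to proceed with inversion at the tertiary carbon, as is usual for this reaction class.
Remark: steps 1–2 are common, steps 3–12 give dioxane aldehyde 15, steps 13–14 give acyclic aldehyde 17, steps 15–20 give linchpin 25, and steps 21–23 join the pieces and finish.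

Step 1
Reactants: 1 geraniol
Product: 2 (2R,3R)-2,3-epoxygeraniol, [(2R,3R)-3-methyl-3-(4-methylpent-3-en-1-yl)oxiran-2-yl]methanol
Conditions: Ti(OiPr)4 (cat.), D-(−)-diethyl tartrate, t-BuOOH, 4 Å molecular sieves, CH2Cl2, −20 °C
Reagents that add atoms: tert-butyl hydroperoxide, CC(C)(C)OO
Why: Sharpless asymmetric epoxidation acts only on the allylic C2=C3 alkene, and the D-tartrate ligand delivers oxygen to the face that gives the (2R,3R)-epoxide, whose C3 becomes C6 and C14 of the target after inversion.

Step 2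
Reactants: 2 (2R,3R)-2,3-epoxygeraniol; 3 hydrogen peroxide
Product: 4 (2R,3S)-3-hydroperoxy-3,7-dimethyloct-6-ene-1,2-diol
Conditions: anhydrous H2O2 in Et2O, H3PMo12O40 (cat.), 0 °C → rt
Reagents that add atoms: hydrogen peroxide, OO
Why: In this molybdenum-catalysed perhydrolysis of a trisubstituted epoxide, H2O2 should open the activated oxirane at the tertiary carbon (C2 is deactivated by the adjacent CH2OH) in a borderline SN2 process with inversion, which sets the (3S) peroxide-bearing quaternary centre and leaves C2 untouched.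

Step 3
Reactants: 4 (2R,3S)-3-hydroperoxy-3,7-dimethyloct-6-ene-1,2-diol
Product: 5 (4R)-4-[(2S)-2-[(2-methoxypropan-2-yl)peroxy]-6-methylhept-5-en-2-yl]-2,2-dimethyl-1,3-dioxolane
Conditions: 2-methoxypropene (excess), PPTS (cat.), CH2Cl2, 0 °C; Et3N quench
Reagents that add atoms: 2-methoxypropene, COC(C)=C
Why: Acid-catalysed ketalisation with the enol ether should cap the hydroperoxide as its 2-methoxyprop-2-yl peroxyketal and close the 1,2-diol (the latent C7 aldehyde) to a dioxolane in one operation, without touching a stereocentre.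

Step 4
Reactants: 5 dioxolane peroxyketal
Product: 6 (4S)-4-[(4R)-2,2-dimethyl-1,3-dioxolan-4-yl]-4-[(2-methoxypropan-2-yl)peroxy]pentanal
Conditions: O3, CH2Cl2/MeOH, NaHCO3, −78 °C; then Me2S, −78 °C → rt
Reagents that add atoms: ozone, [O-][O+]=O
Why: Ozonolysis of the only alkene with reductive work-up removes the isopropylidene terminus as acetone and exposes the C3 aldehyde, and dimethyl sulfide reduces the methoxy hydroperoxide but not the dialkyl peroxyketal.

Step 5
Reactants: 6 C3 aldehyde
Product: 7 (3S,4R,7S)-7-[(4R)-2,2-dimethyl-1,3-dioxolan-4-yl]-7-[(2-methoxypropan-2-yl)peroxy]-3-methyloct-1-en-4-ol (anti homoallylic alcohol; target C2 methyl, C3 hydroxyl)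
Conditions: trans-but-2-ene, KOtBu, n-BuLi, THF, −78 → −45 °C; (−)-Ipc2BOMe, −78 °C; BF3·OEt2, −78 °C; then 6, −78 °C; NaBO3·4H2O, THF/H2O, rt
Reagents that add atoms: trans-but-2-ene, C/C=C/C, delivered as (E)-crotyldiisopinocampheylborane of the (+)-α-pinene series, C/C=C/CB([C@@H]1C[C@@H]2C[C@H]([C@H]1C)C2(C)C)[C@@H]1C[C@@H]2C[C@H]([C@H]1C)C2(C)C
Why: Brown crotylboration through a closed chair transition state should give the anti C2-methyl/C3-hydroxyl pair from the (E)-crotyl geometry, with the isopinocampheyl groups directing attack to the Si face of the aldehyde (reagent control, C6 being too remote to interfere), so that the carbinol is (R) and the vinyl group serves as a latent C1 carboxyl.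

Step 6
Reactants: 7 anti homoallylic alcohol
Product: 8 (3S,4R,7S)-7-[(4R)-2,2-dimethyl-1,3-dioxolan-4-yl]-7-[(2-methoxypropan-2-yl)peroxy]-3-methyloct-1-en-4-yl methanesulfonate
Conditions: MsCl, Et3N, CH2Cl2, 0 °C
Reagents that add atoms: methanesulfonyl chloride, CS(=O)(=O)Cl
Why: Sulfonylation of the secondary alcohol with retention turns the C3 oxygen into a leaving group while the hydroperoxide is still masked.

Step 7
Reactants: 8 mesylate peroxyketal
Product: 9 (3S,4R,7S)-7-[(4R)-2,2-dimethyl-1,3-dioxolan-4-yl]-7-hydroperoxy-3-methyloct-1-en-4-yl methanesulfonate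
Conditions: AcOH/THF/H2O, rt
Reagents that add atoms: none
Why: Mild acid hydrolysis should cleave the acyclic peroxyketal much faster than the cyclic dioxolane or the secondary mesylate and so release the tertiary hydroperoxide.

Step 8
Reactants: 9 hydroperoxy mesylate
Product: 10 (3S,6S)-3-[(2S)-but-3-en-2-yl]-6-[(4R)-2,2-dimethyl-1,3-dioxolan-4-yl]-6-methyl-1,2-dioxane
Conditions: KOtBu (1.05 equiv), 18-crown-6, THF, 0 °C
Reagents that add atoms: none
Why: The hydroperoxide is the only acidic site, and its anion should displace the C3 mesylate in a 6-exo-tet intramolecular SN2 alkylation with inversion, converting the (R) mesylate carbon into the (3S) ring carbon; keeping C1 as a vinyl group avoids the elimination that a β-sulfonyloxy ester would suffer.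

Step 9
Reactants: 10 vinyl dioxane
Product: 11 (2R)-2-[(3S,6S)-6-[(4R)-2,2-dimethyl-1,3-dioxolan-4-yl]-6-methyl-1,2-dioxan-3-yl]propanal
Conditions: O3, CH2Cl2/MeOH, −78 °C; then Me2S, −78 °C → rt; crude product used at once
Reagents that add atoms: ozone, [O-][O+]=O
Why: Ozonolysis of the terminal vinyl group gives the C1 aldehyde, the dialkyl peroxide ring and the dioxolane being inert to ozone and dimethyl sulfide, and the epimerisable aldehyde is not stored.

Step 10
Reactants: 11 C1 aldehyde
Product: 12 (2R)-2-[(3S,6S)-6-[(4R)-2,2-dimethyl-1,3-dioxolan-4-yl]-6-methyl-1,2-dioxan-3-yl]propanoic acid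
Conditions: NaClO2, NaH2PO4, 2-methyl-2-butene, t-BuOH/H2O, 0 °C → rt
Reagents that add atoms: sodium chlorite, [Na+].[O-]Cl=O
Why: Pinnick oxidation converts the aldehyde to the acid under buffered, weakly acidic conditions that should neither epimerise C2 nor open the ring by retro-conjugate addition.

Step 11
Reactants: 12 dioxane acid
Product: 13 methyl (2R)-2-[(3S,6S)-6-[(4R)-2,2-dimethyl-1,3-dioxolan-4-yl]-6-methyl-1,2-dioxan-3-yl]propanoate
Conditions: Me3SiCHN2, MeOH/toluene, 0 °C
Reagents that add atoms: (trimethylsilyl)diazomethane, C[Si](C)(C)C=[N+]=[N-]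
Why: Esterification with the diazoalkane is neutral and fast, so C2 and the peroxide ring are not exposed to base.

Step 12
Reactants: 13 dioxane ester acetonide
Product: 15 methyl (2R)-2-[(3S,6S)-6-formyl-6-methyl-1,2-dioxan-3-yl]propanoate (dioxane C7 aldehyde), via dioxane diol 14 (not isolated)
Conditions: H5IO6, EtOAc, rt
Reagents that add atoms: none
Why: Periodic acid should hydrolyse the terminal dioxolane and cleave the liberated 1,2-diol in the same flask (acetal hydrolysis, then Malaprade glycol cleavage), giving the non-enolisable C7 aldehyde without touching C6, C3 or C2.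

Step 13
Reactants: 4 (2R,3S)-3-hydroperoxy-3,7-dimethyloct-6-ene-1,2-diol
Product: 16 (2R,3S)-3-[(2-methoxypropan-2-yl)peroxy]-3,7-dimethyloct-6-ene-1,2-diol
Conditions: 2-methoxypropene (1.05 equiv), PPTS (cat.), CH2Cl2, −40 → −20 °C; Et3N quench at −20 °C
Reagents that add atoms: 2-methoxypropene, COC(C)=C
Why: Chemoselective ketalisation is expected because the unhindered, α-effect-activated terminal oxygen of the hydroperoxide should react faster than the alcohols at low temperature with one equivalent of enol ether, and any over-ketalised material is compound 5 and can be fed into step 4.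

Step 14
Reactants: 16 peroxyketal diol
Product: 17 (2S)-2-[(2-methoxypropan-2-yl)peroxy]-2,6-dimethylhept-5-enal (acyclic C13–C18 aldehyde)
Conditions: NaIO4, THF/aqueous NaH2PO4–Na2HPO4 buffer (pH 7), 0 °C → rt
Reagents that add atoms: none
Why: Malaprade glycol cleavage at neutral pH removes C1 as formaldehyde and gives the α-peroxy aldehyde, whose quaternary α-carbon cannot epimerise and whose peroxyketal is stable at pH 7.

Step 15
Reactants: 18 methyl hydrogen (R)-3-methylglutarate
Product: 19 methyl (3R)-5-hydroxy-3-methylpentanoate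
Conditions: BH3·SMe2, THF, 0 °C → rt; MeOH quench
Reagents that add atoms: none
Why: Borane reduces the carboxylic acid through its acyloxyborane much faster than the ester, so the acid-derived arm becomes the future C12 terminus and the C10 stereocentre is not touched.

Step 16
Reactants: 19 hydroxy ester
Product: 20 methyl (3S)-5-chloro-3-methylpentanoate
Conditions: PPh3, N-chlorosuccinimide, CH2Cl2, 0 °C → rt
Reagents that add atoms: N-chlorosuccinimide, O=C1CCC(=O)N1Cl
Why: Appel-type chlorination of the primary alcohol installs a latent iodide that is inert to the hydride, Mitsunobu and oxidation steps that follow, so no protecting group is needed.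

Step 17
Reactants: 20 chloro ester
Product: 21 (3S)-5-chloro-3-methylpentan-1-ol
Conditions: i-Bu2AlH, CH2Cl2, −78 → 0 °C; aqueous potassium sodium tartrate (KNaC4H4O6) work-up
Reagents that add atoms: none
Why: Hydride reduction of the ester gives the primary alcohol at the future C8, and a primary alkyl chloride is not reduced under these conditions.

Step 18
Reactants: 21 chloro alcohol
Product: 22 5-{[(3S)-5-chloro-3-methylpentyl]sulfanyl}-1-phenyl-1H-tetrazole
Conditions: 1-phenyl-1H-tetrazole-5-thiol, PPh3, DIAD, THF, 0 °C → rt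
Reagents that add atoms: 1-phenyl-1H-tetrazole-5-thiol, Sc1nnnn1-c1ccccc1
Why: Mitsunobu thioetherification of the primary alcohol with the acidic heteroaryl thiol is fast at 0 °C, whereas displacement of the alkyl chloride by the thiolate is slow.

Step 19
Reactants: 22 tetrazolyl sulfide
Product: 23 5-{[(3S)-5-chloro-3-methylpentyl]sulfonyl}-1-phenyl-1H-tetrazole
Conditions: (NH4)6Mo7O24·4H2O (cat.), 30% aqueous H2O2, EtOH, 0 °C → rt
Reagents that add atoms: hydrogen peroxide, OO
Why: Molybdate-catalysed oxidation takes the sulfide through the sulfoxide to the sulfone and has nothing else to oxidise in this molecule.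

Step 20
Reactants: 23 chloro sulfone
Product: 25 [(3R)-3-methyl-5-[(1-phenyl-1H-tetrazol-5-yl)sulfonyl]pentyl]triphenylphosphonium iodide (linchpin), via iodo sulfone 24 (not isolated)
Conditions: NaI, PPh3, MeCN, reflux
Reagents that add atoms: sodium iodide, [Na+].[I-]; triphenylphosphine, c1ccc(cc1)P(c1ccccc1)c1ccccc1
Why: Finkelstein exchange gives the primary iodide in the flask, which quaternises triphenylphosphine by SN2 at the unhindered C12, and the salt should crystallise free of neutral material.

Step 21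
Reactants: 25 linchpin phosphonium iodide; 17 acyclic C13–C18 aldehyde; 15 dioxane C7 aldehyde
Product: 28 diene with the full skeleton, E at C7 and Z at C12, C14 peroxide as 2-methoxyprop-2-yl peroxyketal, via ylide 26 (not isolated), via Z-alkenyl sulfone 27 (not isolated)
Conditions: 25, NaN(SiMe3)2 (1.0 equiv), THF, −78 °C; 17 (1.0 equiv), −78 °C → rt; recool to −78 °C, add 15 (1.0 equiv), then KN(SiMe3)2 (1.0 equiv) dropwise, −78 °C → rt
Reagents that add atoms: none
Why: NaN(SiMe3)2 removes a proton from C12, the carbon next to phosphorus and the stronger of the two carbon acids in 25 (pKa near 22 in DMSO against an estimated mid-twenties value for C8 next to the tetrazolyl sulfone), and ylide 26 adds to the hindered aldehyde 17 to give an oxaphosphetane that collapses to the C12=C13 alkene of 27 and Ph3PO. With 15 then in the flask, KN(SiMe3)2 deprotonates C8, the sulfonyl carbanion adds to the C7 aldehyde, the tetrazole migrates from sulfur to the new alkoxide (Smiles rearrangement), and loss of SO2 and the tetrazolone anion forms the C7=C8 alkene of 28. The closest known reactions are the salt-free Wittig and the Julia–Kocienski olefinations of α-peroxy aldehydes, run here one after the other on a single bifunctional reagent. No ring is closed and no stereocentre is created, and the expected Z geometry at C12 and E geometry at C7 are of no consequence because step 22 saturates both alkenes. The step needs site selectivity between the two nucleophilic ends and tolerance of the peroxides: the acidity gap and the order of addition assign each end to its aldehyde, the fully substituted carbons C6 and C14 exclude enolisation of either aldehyde and β-elimination of either peroxide, and the C14 hydroperoxide is masked as a base-stable peroxyketal. The one base-sensitive site, C2–H next to the ester and β to the ring oxygen, is protected by adding no more than one equivalent of the potassium amide slowly to the premixed sulfone and aldehyde at −78 °C, so that the amide is consumed at C8 as it arrives.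

Step 22
Reactants: 28 diene peroxyketal
Product: 29 methyl (2R)-2-[(3S,6R)-6-[(4S,8R)-8-[(2-methoxypropan-2-yl)peroxy]-4,8,12-trimethyltridec-11-en-1-yl]-6-methyl-1,2-dioxan-3-yl]propanoate
Conditions: 2-nitrobenzenesulfonohydrazide (excess, in portions), Et3N, CH2Cl2, rt
Reagents that add atoms: none
Why: Diimide generated in the flask transfers H2 by concerted syn addition to the two 1,2-disubstituted alkenes faster than to the trisubstituted C17=C18 alkene and, unlike catalytic hydrogenation, should leave both O–O bonds intact.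

Step 23
Reactants: 29 saturated peroxyketal
Product: 30 methyl (2R)-2-[(3S,6R)-6-[(4R,8R)-8-hydroperoxy-4,8,12-trimethyltridec-11-en-1-yl]-6-methyl-1,2-dioxan-3-yl]propanoate (target, CNP0381652.2)
Conditions: AcOH/THF/H2O, rt
Reagents that add atoms: none
Why: Mild acid hydrolysis of the acyclic peroxyketal releases the C14 hydroperoxide under conditions that should spare the dialkyl peroxide ring, the methyl ester and the trisubstituted alkene.

Compound list
1 | geraniol | CC(C)=CCC/C(C)=C/CO | starting material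
2 | [(2R,3R)-3-methyl-3-(4-methylpent-3-en-1-yl)oxiran-2-yl]methanol | OC[C@H]1O[C@]1(C)CCC=C(C)C | intermediate
3 | hydrogen peroxide | OO | starting material
4 | (2R,3S)-3-hydroperoxy-3,7-dimethyloct-6-ene-1,2-diol | OC[C@@H](O)[C@](C)(CCC=C(C)C)OO | intermediate
5 | (4R)-4-[(2S)-2-[(2-methoxypropan-2-yl)peroxy]-6-methylhept-5-en-2-yl]-2,2-dimethyl-1,3-dioxolane | CC1(C)OC[C@@H](O1)[C@](C)(CCC=C(C)C)OOC(C)(C)OC | intermediate
6 | (4S)-4-[(4R)-2,2-dimethyl-1,3-dioxolan-4-yl]-4-[(2-methoxypropan-2-yl)peroxy]pentanal | CC1(C)OC[C@@H](O1)[C@](C)(CCC=O)OOC(C)(C)OC | intermediate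
7 | (3S,4R,7S)-7-[(4R)-2,2-dimethyl-1,3-dioxolan-4-yl]-7-[(2-methoxypropan-2-yl)peroxy]-3-methyloct-1-en-4-ol | C=C[C@H](C)[C@H](O)CC[C@](C)(OOC(C)(C)OC)[C@H]1COC(C)(C)O1 | intermediate
8 | (3S,4R,7S)-7-[(4R)-2,2-dimethyl-1,3-dioxolan-4-yl]-7-[(2-methoxypropan-2-yl)peroxy]-3-methyloct-1-en-4-yl methanesulfonate | C=C[C@H](C)[C@H](OS(C)(=O)=O)CC[C@](C)(OOC(C)(C)OC)[C@H]1COC(C)(C)O1 | intermediate
9 | (3S,4R,7S)-7-[(4R)-2,2-dimethyl-1,3-dioxolan-4-yl]-7-hydroperoxy-3-methyloct-1-en-4-yl methanesulfonate | C=C[C@H](C)[C@H](OS(C)(=O)=O)CC[C@](C)(OO)[C@H]1COC(C)(C)O1 | intermediate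
10 | (3S,6S)-3-[(2S)-but-3-en-2-yl]-6-[(4R)-2,2-dimethyl-1,3-dioxolan-4-yl]-6-methyl-1,2-dioxane | C=C[C@H](C)[C@@H]1CC[C@@](C)([C@H]2COC(C)(C)O2)OO1 | intermediate
11 | (2R)-2-[(3S,6S)-6-[(4R)-2,2-dimethyl-1,3-dioxolan-4-yl]-6-methyl-1,2-dioxan-3-yl]propanal | O=C[C@H](C)[C@@H]1CC[C@@](C)([C@H]2COC(C)(C)O2)OO1 | intermediate
12 | (2R)-2-[(3S,6S)-6-[(4R)-2,2-dimethyl-1,3-dioxolan-4-yl]-6-methyl-1,2-dioxan-3-yl]propanoic acid | OC(=O)[C@H](C)[C@@H]1CC[C@@](C)([C@H]2COC(C)(C)O2)OO1 | intermediate
13 | methyl (2R)-2-[(3S,6S)-6-[(4R)-2,2-dimethyl-1,3-dioxolan-4-yl]-6-methyl-1,2-dioxan-3-yl]propanoate | COC(=O)[C@H](C)[C@@H]1CC[C@@](C)([C@H]2COC(C)(C)O2)OO1 | intermediate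
14 | methyl (2R)-2-[(3S,6S)-6-[(1R)-1,2-dihydroxyethyl]-6-methyl-1,2-dioxan-3-yl]propanoate | COC(=O)[C@H](C)[C@@H]1CC[C@@](C)([C@H](O)CO)OO1 | intermediate
15 | methyl (2R)-2-[(3S,6S)-6-formyl-6-methyl-1,2-dioxan-3-yl]propanoate | COC(=O)[C@H](C)[C@@H]1CC[C@@](C)(C=O)OO1 | intermediate
16 | (2R,3S)-3-[(2-methoxypropan-2-yl)peroxy]-3,7-dimethyloct-6-ene-1,2-diol | OC[C@@H](O)[C@](C)(CCC=C(C)C)OOC(C)(C)OC | intermediate
17 | (2S)-2-[(2-methoxypropan-2-yl)peroxy]-2,6-dimethylhept-5-enal | O=C[C@](C)(CCC=C(C)C)OOC(C)(C)OC | intermediate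
18 | methyl hydrogen (R)-3-methylglutarate, (3R)-5-methoxy-3-methyl-5-oxopentanoic acid | COC(=O)C[C@H](C)CC(=O)O | starting material
19 | methyl (3R)-5-hydroxy-3-methylpentanoate | COC(=O)C[C@H](C)CCO | intermediate
20 | methyl (3S)-5-chloro-3-methylpentanoate | COC(=O)C[C@H](C)CCCl | intermediate
21 | (3S)-5-chloro-3-methylpentan-1-ol | OCC[C@H](C)CCCl | intermediate
22 | 5-{[(3S)-5-chloro-3-methylpentyl]sulfanyl}-1-phenyl-1H-tetrazole | c1ccccc1-n1nnnc1SCC[C@H](C)CCCl | intermediate
23 | 5-{[(3S)-5-chloro-3-methylpentyl]sulfonyl}-1-phenyl-1H-tetrazole | O=S(=O)(CC[C@H](C)CCCl)c1nnnn1-c1ccccc1 | intermediate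
24 | 5-{[(3S)-5-iodo-3-methylpentyl]sulfonyl}-1-phenyl-1H-tetrazole | O=S(=O)(CC[C@H](C)CCI)c1nnnn1-c1ccccc1 | intermediate
25 | [(3R)-3-methyl-5-[(1-phenyl-1H-tetrazol-5-yl)sulfonyl]pentyl]triphenylphosphonium iodide | O=S(=O)(CC[C@H](C)CC[P+](c1ccccc1)(c1ccccc1)c1ccccc1)c1nnnn1-c1ccccc1.[I-] | intermediate
26 | 5-{[(3R)-3-methyl-5-(triphenyl-λ5-phosphanylidene)pentyl]sulfonyl}-1-phenyl-1H-tetrazole (ylide) | O=S(=O)(CC[C@H](C)CC=P(c1ccccc1)(c1ccccc1)c1ccccc1)c1nnnn1-c1ccccc1 | intermediate
27 | 5-{[(3R,5Z,7S)-7-[(2-methoxypropan-2-yl)peroxy]-3,7,11-trimethyldodeca-5,10-dien-1-yl]sulfonyl}-1-phenyl-1H-tetrazole | O=S(=O)(CC[C@H](C)C/C=C\[C@](C)(CCC=C(C)C)OOC(C)(C)OC)c1nnnn1-c1ccccc1 | intermediate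
28 | methyl (2R)-2-[(3S,6S)-6-[(1E,4S,6Z,8S)-8-[(2-methoxypropan-2-yl)peroxy]-4,8,12-trimethyltrideca-1,6,11-trien-1-yl]-6-methyl-1,2-dioxan-3-yl]propanoate | COC(=O)[C@H](C)[C@@H]1CC[C@@](C)(/C=C/C[C@H](C)C/C=C\[C@](C)(CCC=C(C)C)OOC(C)(C)OC)OO1 | intermediate
29 | methyl (2R)-2-[(3S,6R)-6-[(4S,8R)-8-[(2-methoxypropan-2-yl)peroxy]-4,8,12-trimethyltridec-11-en-1-yl]-6-methyl-1,2-dioxan-3-yl]propanoate | COC(=O)[C@H](C)[C@@H]1CC[C@@](C)(CCC[C@H](C)CCC[C@](C)(CCC=C(C)C)OOC(C)(C)OC)OO1 | intermediate
30 | methyl (2R)-2-[(3S,6R)-6-[(4R,8R)-8-hydroperoxy-4,8,12-trimethyltridec-11-en-1-yl]-6-methyl-1,2-dioxan-3-yl]propanoate | COC(=O)[C@H](C)[C@@H]1CC[C@@](C)(CCC[C@H](C)CCC[C@](C)(CCC=C(C)C)OO)OO1 | target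

Total step count: 23 steps.
Longest linear sequence: 15 steps (steps 1–12, then 21–23).

Steps most likely to fail

Step 21. The two acidic sites of the linchpin may not be discriminated cleanly, so that ylide and sulfonyl anion form together and give cross-coupled or doubly C13-capped products. The ylide may also attack the tetrazolyl sulfone, or excess amide may open the dioxane at C2/C3. The fallback separates the two olefinations and runs both as Julia–Kocienski reactions; it sets out from 23 and 15 and returns at 29. Chloro sulfone 23, which has no second acidic site, is condensed with aldehyde 15 (KN(SiMe3)2, THF, −78 °C) to give the (E)-chloroalkene, methyl (2R)-2-[(3S,6S)-6-[(1E,4S)-6-chloro-4-methylhex-1-en-1-yl]-6-methyl-1,2-dioxan-3-yl]propanoate F1. Displacement of chloride with sodium 1-phenyl-1H-tetrazole-5-thiolate (NaI cat., DMF, 50 °C) gives the tetrazolyl sulfide F2. Oxidation with (NH4)6Mo7O24·4H2O and H2O2 in EtOH, which has only a disubstituted alkene and a dialkyl peroxide to spare, gives the tetrazolyl sulfone F3. A second Julia–Kocienski reaction of F3 with 17 gives the (7E,12E)-diene F4, which is reduced under the conditions of step 22 to 29.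

Step 8. Displacement at the hindered secondary carbon may be slow, so that E2 elimination toward the allylic C2–H or base-induced fragmentation of the peroxide competes. The fallback closes the ring by conjugate addition; it sets out from 6 and returns at 13. Wittig olefination of 6 with methyl 2-(triphenyl-λ5-phosphanylidene)propanoate (CH2Cl2, rt) gives the (E)-enoate, methyl (2E,6S)-6-[(4R)-2,2-dimethyl-1,3-dioxolan-4-yl]-6-[(2-methoxypropan-2-yl)peroxy]-2-methylhept-2-enoate F5. Aqueous AcOH in THF frees the hydroperoxy enoate F6. Et2NH in CF3CH2OH closes the 1,2-dioxane by 6-exo-trig addition of the hydroperoxide to the enoate. This route is less selective, because neither the face of addition at C3 nor the protonation at C2 is controlled, so 13 would have to be separated from its C2/C3 diastereomers by chromatography.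

Step 13. Chemoselectivity may be lost, through ketalisation of the diol (dioxolane formation) or acid-mediated closure of the hydroxy peroxyketal onto the neighbouring hydroxyl. The fallback removes the competing primary hydroxyl before the peroxide is made; it sets out from 2 and returns at 16. Silylation of 2 (t-BuPh2SiCl, imidazole, DMF) gives the epoxy silyl ether F7. Perhydrolysis as in step 2 gives the hydroperoxy alcohol F8, in which only a hindered secondary hydroxyl remains. Ketalisation with 2-methoxypropene and PPTS gives the peroxyketal silyl ether F9. Bu4NF in THF removes the silyl group without affecting the peroxyketal and gives 16.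

Further compounds
F1 | step 21 | methyl (2R)-2-[(3S,6S)-6-[(1E,4S)-6-chloro-4-methylhex-1-en-1-yl]-6-methyl-1,2-dioxan-3-yl]propanoate | COC(=O)[C@H](C)[C@@H]1CC[C@@](C)(/C=C/C[C@H](C)CCCl)OO1
F2 | step 21 | methyl (2R)-2-[(3S,6S)-6-methyl-6-[(1E,4S)-4-methyl-6-[(1-phenyl-1H-tetrazol-5-yl)sulfanyl]hex-1-en-1-yl]-1,2-dioxan-3-yl]propanoate | COC(=O)[C@H](C)[C@@H]1CC[C@@](C)(/C=C/C[C@H](C)CCSc2nnnn2-c2ccccc2)OO1
F3 | step 21 | methyl (2R)-2-[(3S,6S)-6-methyl-6-[(1E,4S)-4-methyl-6-[(1-phenyl-1H-tetrazol-5-yl)sulfonyl]hex-1-en-1-yl]-1,2-dioxan-3-yl]propanoate | COC(=O)[C@H](C)[C@@H]1CC[C@@](C)(/C=C/C[C@H](C)CCS(=O)(=O)c2nnnn2-c2ccccc2)OO1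
F4 | step 21 | methyl (2R)-2-[(3S,6S)-6-[(1E,4S,6E,8S)-8-[(2-methoxypropan-2-yl)peroxy]-4,8,12-trimethyltrideca-1,6,11-trien-1-yl]-6-methyl-1,2-dioxan-3-yl]propanoate | COC(=O)[C@H](C)[C@@H]1CC[C@@](C)(/C=C/C[C@H](C)C/C=C/[C@](C)(CCC=C(C)C)OOC(C)(C)OC)OO1
F5 | step 8 | methyl (2E,6S)-6-[(4R)-2,2-dimethyl-1,3-dioxolan-4-yl]-6-[(2-methoxypropan-2-yl)peroxy]-2-methylhept-2-enoate | CC1(C)OC[C@@H](O1)[C@](C)(CC/C=C(\C)C(=O)OC)OOC(C)(C)OC
F6 | step 8 | methyl (2E,6S)-6-[(4R)-2,2-dimethyl-1,3-dioxolan-4-yl]-6-hydroperoxy-2-methylhept-2-enoate | CC1(C)OC[C@@H](O1)[C@](C)(CC/C=C(\C)C(=O)OC)OO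
F7 | step 13 | tert-butyl{[(2R,3R)-3-methyl-3-(4-methylpent-3-en-1-yl)oxiran-2-yl]methoxy}diphenylsilane | CC(C)(C)[Si](c1ccccc1)(c1ccccc1)OC[C@H]1O[C@]1(C)CCC=C(C)C
F8 | step 13 | (2R,3S)-1-[(tert-butyldiphenylsilyl)oxy]-3-hydroperoxy-3,7-dimethyloct-6-en-2-ol | CC(C)(C)[Si](c1ccccc1)(c1ccccc1)OC[C@@H](O)[C@](C)(CCC=C(C)C)OO
F9 | step 13 | (2R,3S)-1-[(tert-butyldiphenylsilyl)oxy]-3-[(2-methoxypropan-2-yl)peroxy]-3,7-dimethyloct-6-en-2-ol | CC(C)(C)[Si](c1ccccc1)(c1ccccc1)OC[C@@H](O)[C@](C)(CCC=C(C)C)OOC(C)(C)OC
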